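The earlier grey run stood at 0.0318 M of target at its last reading although 0.0380 M of coupling partner went in, so it had made less target than one partner for one target would give, and that one-for-one case is the zero of our scale.

in all of them: starting material 0.10 M; free catalyst 1 mol%
- grey: coupling partner 0.38 equiv; run made earlier
- amber: coupling partner 1.8 equiv; run made earlier
- Monday's: coupling partner 0.300 equiv; time 1.0 h
- Tuesday's: coupling partner 1.20 equiv; time 1.5 h

- grey (time / min: target / %, starting material / %): 5.00: 11.0, 89.0; 12.0: 19.4, 80.0; 25.0: 29.7, 72.6; 60.0: 31.8, 67.9
- amber (time / min: target / %, starting material / %): 8.00: 37.9, 62.5; 20.0: 66.8, 32.1; 40.0: 87.7, 14.0; 60.0: 94.3, 6.6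

(scatter of a reading: 1 percentage point)



- which one finishes higher in amount of target, in percent of the starting material charged ("neither" within 2 percentage points) (Monday's / Tuesday's / neither)
- amount of target at the end, in percent of the starting material charged, Monday's
- amount of target at the end, in percent of the starting material charged, Tuesday's

Starting material was still there in grey, 67.9% at 60.0 min, and amber, with more partner, reached 94.3% of target. So we read the coupling partner as the limiting reagent, with part of it lost on another path.

Suppose that loss needs two partners to meet, its rate going with c(coupling partner) squared, while the useful path takes one partner at the catalyst, its rate going with c(coupling partner). At one catalyst loading, partner wasted per partner used is then w·c(coupling partner), with w constant. In grey, wasted over used is 0.195; taking the mean c(coupling partner) as half the charge, w comes to 10.3 M⁻¹. This w, the waste coefficient, partner wasted per partner used and per unit of c(coupling partner), carries the scatter of grey's readings.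

Summed as the partner falls from its charge c to nothing, the rule gives an expected end value of target, ln(1 + w·c)/w. For our own reckoning that is 26.2% on Monday's and 78.2% on Tuesday's, the latter still below the whole starting material. Raising the partner by a factor of 4.00 raises this estimate by a factor of 2.98. Time should not hold either flask far back: the grey readings rose from 29.7% at 25.0 min to 31.8% at 60.0 min, and Monday's, with less partner, gets 1.0 h. Tuesday's gets 1.5 h, longer than the 40.0 min in which amber, with more partner, passed Tuesday's figure.

The forecast also names Tuesday's, with 24% and 89%, saying “That makes partner the limiting reagent at low loading.”, and it stands below our figure on Monday's and above it on Tuesday's.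

The flask gives 26.8% on Monday's and 79.0% on Tuesday's, so Tuesday's finishes higher.

    coupling partner + free catalyst → catalyst intermediate A (k = 240 M⁻¹ min⁻¹)
    catalyst intermediate B → free catalyst + target (k = 30.0 min⁻¹)
    2 coupling partner → homo dimer (k = 0.250 M⁻¹ min⁻¹)
    2 free catalyst ⇌ resting dimer (K = 3600 M⁻¹, k = 5800 M⁻¹ min⁻¹)
    starting material + catalyst intermediate A ⇌ catalyst intermediate B (K = 4.60 M⁻¹, k = 890 M⁻¹ min⁻¹)

At the charge, w·c(coupling partner) is 0.308 on Monday's and 1.23 on Tuesday's. With two partners in each homo dimer, that dimer holds 9.55% of Monday's partner charge at 1.00 h, against 34.1% of Tuesday's at 1.50 h. A neighbour of Monday's charged with 1.20 equiv has by w the expected end value 78.2%; at 1.00 h it gives 77.7%, with 1.2% of its partner left.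

The readings stem from a simulated flask for an exercise; noise was put on by code.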